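## Analysis of the target

Broussoflavonol D (21) is a flavonol, a 3-hydroxy-2-aryl-4H-chromen-4-one made of rings A and C, with a pentasubstituted ring B on C2. Ring A carries hydroxyls on C5 and C7 and a 1,1-dimethylallyl group on C8. Ring B carries a prenyl group on C2', a 2,2-dimethyl-2H-pyran fused across C3'–C4' with its oxygen on C4', and a hydroxyl on C5'. There is no stereogenic centre and no double bond of defined configuration outside a ring, so the problem is one of regiochemistry and chemoselectivity only. The sensitive groups are the oxidisable 3-hydroxypyranone enol, the latent catechol O4'/O5', and three different C5 alkenes (a trisubstituted prenyl alkene, the styrene-type alkene of the chromene and a monosubstituted vinyl group), which rule out electrophilic oxidants and hydrogenation. The hard points are the four contiguous substituents C2'–C5' of ring B, the placement of the tert-alkyl group on C8 and not C6, the introduction of O3 in the presence of the alkenes, and the differentiation of five oxygens so that the right one is free at the decisive moment. The strategy rests on one feature: the O4'–C(CH3)2 bond and the C3'–CH=CH unit of the pyran are what a 3'-prenyl group beside a free 4'-hydroxyl becomes on loss of two hydrogens. The 2'-prenyl group has only carbon neighbours (C1' and C3'), and the C8 substituent has a quaternary benzylic carbon, so neither can follow the same path.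

## Retrosynthetic reasoning

21 from 20. The last operation only uncovers hydroxyls: the four acetal C–O bonds at O3, O5, O7 and O5' of 20 are cut. Ethers of the methoxymethyl type are preferred to esters for a structural reason. An ester on O5' would sit beside the free O4'–H of 18 and could move over to it through a five-membered tetrahedral intermediate, above all in the hot amine medium in which 18 is made. The migrated isomer would have O5'–H free, para to the 2'-prenyl methylene, and O4' blocked, which opens a second oxidation channel and closes the wanted one. An acetal ether cannot migrate. The price is an acidic instead of a basic last step. The structure tolerates it: the 2'-prenyl group has no neighbouring hydroxyl to cyclise onto, the vinyl group on C8 would give only a secondary cation, and the chromene withstands dilute acid.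

20 from 18 (key disconnection). The O4'–C(CH3)2 bond of the pyran is cut and two hydrogens are added back, which gives the 2',3'-diprenyl-4'-phenol 18. No other bond of 20 can be made this late without touching the rest of the molecule, and the pyran is then never carried through base, peroxide or heat. Forward, a high-potential quinone has to take hydride from the C3' methylene only. The resulting ortho-quinone methide 19 then closes to the pyran by itself. The selectivity is built into 18: O4'–H is its only free hydroxyl, the 2'-methylene has an ether and not a hydroxyl para to it, and the C8 group has no benzylic hydrogen.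

18 from 17. The C3'–CH2 bond is cut by a retro-[3,3] shift to the tertiary allyl ether on O4'. This one group does two jobs. It masks O4' through all earlier steps, so that every other oxygen can be capped without selectivity problems. It then delivers the 3'-prenyl group and uncovers O4'–H in a single reagent-free step. C3' is the only ortho carbon with hydrogen, because C5' carries the acetal ether.

17 from 16 from 14. The O3 acetal is removed, then ring C is opened at O1–C2 with removal of O3, which leads to the 2'-hydroxychalcone 14. An Algar–Flynn–Oyamada oxidation forms the O1–C2 bond and installs O3 in one operation, passing through 15. A diketone route would stop at the flavone with C3–H, and oxidising that position afterwards needs electrophilic oxygen, which the three alkenes would not survive. Alkaline peroxide is nucleophilic and leaves isolated alkenes alone.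

14 from 5 and 13. The Cα=Cβ bond is cut (Claisen–Schmidt condensation). This is the convergent step: ring A with its C8 group and ring B with three of its four substituents are finished before they meet.

13 from 10 and 12; 10 from 8 and 9; 8 from 7 from 6. The O4'–C bond of the tertiary ether is made by palladium-catalysed allylic etherification of 10 with the carbonate 12, which comes from 11. This avoids a semi-hydrogenation in the presence of other alkenes. The C2'–CH2 bond is cut next (Stille coupling of 8 with 9). The bromine that marks C2' is already present in 6, so no halogenation has to be done on a ring that carries alkenes or acetals. The two oxygens of 7 are told apart through the dianion: the oxyanion para to the formyl group is delocalised, so the other one, the future O5', takes the acetal. The methyl ethers of 6 are cleaved first, while the molecule still contains nothing sensitive.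

5 from 4 from 3 from 1 and 2. The C8–C bond of the 1,1-dimethylallyl group is cut by a retro-[3,3] shift to the prenyl ether 3. In 3 the two ortho positions are equivalent by symmetry and the para position carries the acetyl group, so 4 is the only possible product. The same shift on a finished flavone 7-O-prenyl ether would have to choose between C6 and C8. The regiochemistry is then fixed by protection. The hydroxyl of 4 between the acetyl and the tert-alkyl group is chelated and buried, stays free in 5, and becomes O1, which places the tert-alkyl group on C8. 3 comes from 1 and 2 by alkylation of the one non-chelated hydroxyl.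

## Alternatives that were turned down

Alternative 1: The bonds C4–C4a and O1–C8a are cut, so that ring A comes from the aryne A2 and C2, C3, C4 and ring B from the arylpropiolic acid A3. Forward, fluoride releases A2 from its silyl triflate. The carboxylate of A3 adds to the aryne carbon remote from the methoxymethoxy group, and the aryl anion formed next to that group takes the acyl group, which gives the ortho-hydroxyaryl ynone A1.
- For: two bonds and a correctly differentiated acylphloroglucinol form in one convergent step, and ring B arrives complete with its pyran. On convergence it is stronger than the chosen route.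
- Against: A1 must still be closed to the flavone A4, which has no oxygen on C3. That oxygen would have to be put in with the chromene, prenyl and allyl ether alkenes all present. The C8 group must then come from a shift of the 7-O-prenyl group of A4, where C6 and C8 are both open. An aryne is also a strong enophile, and both A2 and A3 carry prenyl-type alkenes with allylic hydrogens. A2 and A3 each need several steps.
- Comparison: the chosen strategy gives up some convergence. In return O3 comes with the ring closure, C8 is fixed by symmetry before ring C exists, and no reactive intermediate meets the alkenes.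

Alternative 2: Ring B is cut at C2'–C3' and C1'–C6'. Forward, the 2-pyrone diene of the pyranopyranone A6 adds to the alkynoate A7, and the bicyclic adduct loses its lactone bridge to give the arene A5.
- For: the pentasubstituted ring is built de novo with no halogenation and no tin, and the pyran is in place from the start. On those points it is stronger than the chosen route.
- Against: the orientation of the cycloaddition is not secured. The donor on C4 of the pyrone and the ring oxygen favour the needed bond from the fused terminus to the prenyl-bearing alkyne carbon, but the silyloxy group on C5 works the other way. That terminus is also fully substituted. The temperatures of pyrone cycloadditions endanger the 2H-pyran, which can ring-open. A6 is itself a multistep target, and A5 is only a ring B ester. Ring C, O3 and ring A would all remain to be solved.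
- Comparison: the chosen route obtains the same substitution pattern from a purchasable bromoarene in four steps whose regiochemistry follows from ground-state properties, and spends its one uncertain step where it ends the synthesis.

Alternative 3: Ring C is cut at C2=C3. Forward, the ylide carbon of the phosphorane A9 attacks the aryl ester carbonyl in an intramolecular Wittig reaction, the phosphorus leaves as its oxide, and the flavone A8 results.
- For: the closure is neutral and can only give the six-membered ring, so there is no aurone problem and no acidic dehydration. On ring-size control it is stronger than the oxidative chalcone cyclisation used here.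
- Against: A8 has C3–H, so O3 must be introduced at the very end on a molecule with the chromene, the prenyl group and the vinyl group. Making A9 needs α-halogenation of a methyl ketone on an electron-rich ring that already carries an alkene. It also needs acylation of the phenol wedged between the acyl and the tert-alkyl group by an ortho-substituted aroyl donor.
- Comparison: the chosen strategy accepts the known weakness of the peroxide cyclisation and answers it with a fallback. In return it never has to oxidise C3 of a finished flavone and never has to esterify the most hindered oxygen.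

Key step: step 13

Remark on the chemistry: 6, 9 and 11 are taken as purchasable, and all hydroxyls other than O4' are carried as methoxymethyl ethers, so the final deprotection is acidic.

## Route

Step 1
Reactants: 1 2,4,6-trihydroxyacetophenone; 2 prenyl bromide
Product: 3 1-[2,6-dihydroxy-4-(3-methylbut-2-enyloxy)phenyl]ethanone
Conditions: K2CO3 (1.1 equiv), acetone, rt
Reagents that add atoms: none
Why: Williamson ether synthesis; the 4-hydroxyl para to the acetyl group is the most acidic and the only one not hydrogen-bonded to the carbonyl, so one equivalent of base and of 2 should alkylate it alone, and acetone disfavours C-alkylation of the phloroglucinol ring.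

Step 2
Reactants: 3 1-[2,6-dihydroxy-4-(3-methylbut-2-enyloxy)phenyl]ethanone
Product: 4 1-[2,4,6-trihydroxy-3-(2-methylbut-3-en-2-yl)phenyl]ethanone
Conditions: PhNEt2, 190 °C, Ar
Reagents that add atoms: none
Why: Aromatic Claisen rearrangement; the [3,3] shift moves the C5 unit with allylic inversion to the ortho carbon as a 1,1-dimethylallyl group, the two ortho positions are equivalent and the para position is blocked by the acetyl group, and the basic amine solvent suppresses acid-catalysed closure of the new phenol onto the vinyl group.

Step 3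
Reactants: 4 1-[2,4,6-trihydroxy-3-(2-methylbut-3-en-2-yl)phenyl]ethanone
Product: 5 1-[2-hydroxy-4,6-bis(methoxymethoxy)-3-(2-methylbut-3-en-2-yl)phenyl]ethanone
Conditions: MOMCl (2.2 equiv), iPr2NEt, CH2Cl2, 0 °C to rt
Reagents that add atoms: chloromethyl methyl ether, COCCl
Why: Acetal ether formation; the hydroxyl between the acetyl and the tert-alkyl group is chelated to the carbonyl and sterically buried, so two equivalents of the chloride should cap O4 and O6 and leave it free, which decides that this oxygen becomes O1 and the tert-alkyl group ends on C8.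

Step 4
Reactants: 6 2-bromo-4,5-dimethoxybenzaldehyde
Product: 7 2-bromo-4,5-dihydroxybenzaldehyde
Conditions: BBr3 (2.5 equiv), CH2Cl2, −78 °C to rt; H2O
Reagents that add atoms: none
Why: Lewis-acid cleavage of aryl methyl ethers (boron coordination, bromide attack on methyl); it is placed first because nothing acid- or bromide-sensitive is yet present, and the aldehyde and aryl bromide are unaffected.

Step 5
Reactants: 7 2-bromo-4,5-dihydroxybenzaldehyde
Product: 8 2-bromo-4-hydroxy-5-(methoxymethoxy)benzaldehyde
Conditions: NaH (2.1 equiv), DMF, 0 °C; MOMCl (1.0 equiv); cold dilute HCl work-up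
Reagents that add atoms: chloromethyl methyl ether, COCCl
Why: Regioselective mono-alkylation of a catechol dianion; the oxyanion para to the formyl group is delocalised into the carbonyl like a vinylogous carboxylate, so the localised oxyanion on C5 is the stronger nucleophile and should take the single equivalent of electrophile.

Step 6
Reactants: 8 2-bromo-4-hydroxy-5-(methoxymethoxy)benzaldehyde; 9 tributyl(3-methylbut-2-enyl)stannane
Product: 10 4-hydroxy-5-(methoxymethoxy)-2-(3-methylbut-2-enyl)benzaldehyde
Conditions: Pd(PPh3)4 (5 mol%), DMF, 90 °C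
Reagents that add atoms: none
Why: Stille coupling; the C–Br bond is activated toward zerovalent palladium by the ortho formyl group, and after transmetalation reductive elimination at the less substituted allyl terminus should give the linear prenyl arene under neutral conditions that tolerate the phenol, the aldehyde and the acetal.

Step 7
Reactants: 11 2-methylbut-3-en-2-ol
Product: 12 tert-butyl 2-methylbut-3-en-2-yl carbonate
Conditions: n-BuLi, THF, 0 °C; Boc2O
Reagents that add atoms: di-tert-butyl dicarbonate, CC(C)(C)OC(=O)OC(=O)OC(C)(C)C
Why: Acylation of the lithium alkoxide of the tertiary alcohol gives the mixed carbonate, the usual leaving group for palladium-catalysed allylic substitution.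

Step 8
Reactants: 10 4-hydroxy-5-(methoxymethoxy)-2-(3-methylbut-2-enyl)benzaldehyde; 12 tert-butyl 2-methylbut-3-en-2-yl carbonate
Product: 13 5-(methoxymethoxy)-4-(2-methylbut-3-en-2-yloxy)-2-(3-methylbut-2-enyl)benzaldehyde
Conditions: Pd(PPh3)4 (3 mol%), THF, 0 °C to rt
Reagents that add atoms: none
Why: Tsuji–Trost O-allylation; ionisation of 12 gives the 1,1-dimethyl-π-allyl palladium cation and, after decarboxylation, tert-butoxide that deprotonates the phenol, and the phenoxide attacks the more substituted terminus under kinetic control to give the tertiary ether, so the reaction is kept cold and stopped at full conversion.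

Step 9
Reactants: 5 1-[2-hydroxy-4,6-bis(methoxymethoxy)-3-(2-methylbut-3-en-2-yl)phenyl]ethanone; 13 5-(methoxymethoxy)-4-(2-methylbut-3-en-2-yloxy)-2-(3-methylbut-2-enyl)benzaldehyde
Product: 14 (E)-1-[2-hydroxy-4,6-bis(methoxymethoxy)-3-(2-methylbut-3-en-2-yl)phenyl]-3-[5-(methoxymethoxy)-4-(2-methylbut-3-en-2-yloxy)-2-(3-methylbut-2-enyl)phenyl]prop-2-en-1-one
Conditions: KOH, EtOH, rt
Reagents that add atoms: none
Why: Claisen–Schmidt condensation (aldol addition, then E1cB dehydration) between a methyl ketone and a non-enolisable aldehyde; the E enone is the thermodynamic product, and the tertiary allyl ether and the acetals are stable to hydroxide at room temperature.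

Step 10
Reactants: 14 (E)-1-[2-hydroxy-4,6-bis(methoxymethoxy)-3-(2-methylbut-3-en-2-yl)phenyl]-3-[5-(methoxymethoxy)-4-(2-methylbut-3-en-2-yloxy)-2-(3-methylbut-2-enyl)phenyl]prop-2-en-1-one
Product: 16 3-hydroxy-5,7-bis(methoxymethoxy)-2-[5-(methoxymethoxy)-4-(2-methylbut-3-en-2-yloxy)-2-(3-methylbut-2-enyl)phenyl]-8-(2-methylbut-3-en-2-yl)-4H-chromen-4-one, via trans-dihydroflavonol 15 (not isolated)
Conditions: 30% H2O2, aq. NaOH, MeOH, 0 °C to rt
Reagents that add atoms: hydrogen peroxide, OO
Why: Algar–Flynn–Oyamada oxidation; hydroperoxide adds to the enone, the 2'-phenoxide closes ring C at the benzylic carbon to give 15, and further peroxide dehydrogenates 15 to the flavonol, which erases its two transient stereocentres; the oxidant is nucleophilic and should leave the three isolated alkenes alone.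

Step 11
Reactants: 16 3-hydroxy-5,7-bis(methoxymethoxy)-2-[5-(methoxymethoxy)-4-(2-methylbut-3-en-2-yloxy)-2-(3-methylbut-2-enyl)phenyl]-8-(2-methylbut-3-en-2-yl)-4H-chromen-4-one
Product: 17 3,5,7-tris(methoxymethoxy)-2-[5-(methoxymethoxy)-4-(2-methylbut-3-en-2-yloxy)-2-(3-methylbut-2-enyl)phenyl]-8-(2-methylbut-3-en-2-yl)-4H-chromen-4-one
Conditions: MOMCl, iPr2NEt, CH2Cl2, 0 °C to rt
Reagents that add atoms: chloromethyl methyl ether, COCCl
Why: Acetal ether formation; the enolic 3-hydroxyl is the only free hydroxyl of 16 because O4' is still held as the tertiary allyl ether, so no selectivity is required.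

Step 12
Reactants: 17 3,5,7-tris(methoxymethoxy)-2-[5-(methoxymethoxy)-4-(2-methylbut-3-en-2-yloxy)-2-(3-methylbut-2-enyl)phenyl]-8-(2-methylbut-3-en-2-yl)-4H-chromen-4-one
Product: 18 2-[4-hydroxy-5-(methoxymethoxy)-2,3-bis(3-methylbut-2-enyl)phenyl]-3,5,7-tris(methoxymethoxy)-8-(2-methylbut-3-en-2-yl)-4H-chromen-4-one
Conditions: PhNEt2, 130 °C, Ar
Reagents that add atoms: none
Why: Aromatic Claisen rearrangement of an aryl 1,1-dimethylallyl ether; the [3,3] shift moves the C5 unit with allylic inversion to C3', the only ortho carbon with hydrogen since C5' carries the acetal ether, and rearomatisation releases the 4'-phenol; tertiary allyl aryl ethers rearrange well below the temperature at which the acetals or the C-bound C5 groups would react.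

Step 13
Reactants: 18 2-[4-hydroxy-5-(methoxymethoxy)-2,3-bis(3-methylbut-2-enyl)phenyl]-3,5,7-tris(methoxymethoxy)-8-(2-methylbut-3-en-2-yl)-4H-chromen-4-one
Product: 20 3,5,7-tris(methoxymethoxy)-2-[8-(methoxymethoxy)-2,2-dimethyl-5-(3-methylbut-2-enyl)-2H-chromen-6-yl]-8-(2-methylbut-3-en-2-yl)-4H-chromen-4-one, via ortho-quinone methide 19 (not isolated)
Conditions: DDQ (1.1 equiv), benzene, rt to 60 °C
Reagents that add atoms: none
Why: DDQ forms a charge-transfer complex with the phenolic ring B and abstracts hydride from the C3' methylene, which is benzylic, allylic and ortho to the free 4'-hydroxyl; loss of the phenolic proton gives the ortho-quinone methide 19, whose exocyclic double bond is conjugated with the dimethylvinyl unit. The 1-oxatriene O=C4'–C3'=CH–CH=C(CH3)2 of 19 then closes by a thermal, disrotatory oxa-6π electrocyclisation that forms the O4'–C(CH3)2 bond and restores the aromaticity of ring B. The closest known reaction type is the DDQ cyclodehydrogenation of ortho-prenylphenols to 2,2-dimethyl-2H-chromenes, established for prenylated flavonoids, coumarins and xanthones. The pyran ring is closed in a pericyclic mode (formally 6-endo at the dimethyl-bearing alkene terminus), so no five-membered ether can compete as it would in an ionic addition. No stereocentre is created. The step needs site selectivity among three C5 groups: the 2'-prenyl methylene has carbon neighbours on both sides and a fixed acetal ether, not a hydroxyl, in its para position, so it cannot reach a neutral quinone methide; the C8 substituent has a quaternary benzylic carbon with no hydrogen to give up; and O4'–H is the only free hydroxyl in 18. Ring B is conjugated to the electron-poor pyranone, which slows unassisted hydride abstraction further, and one equivalent of oxidant in a non-nucleophilic solvent limits over-oxidation of the chromene.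

Step 14
Reactants: 20 3,5,7-tris(methoxymethoxy)-2-[8-(methoxymethoxy)-2,2-dimethyl-5-(3-methylbut-2-enyl)-2H-chromen-6-yl]-8-(2-methylbut-3-en-2-yl)-4H-chromen-4-one
Product: 21 broussoflavonol D
Conditions: 3 M aq. HCl, MeOH, 50 °C
Reagents that add atoms: none
Why: Acid-catalysed acetal exchange to methanol removes all four methoxymethyl groups; the 2'-prenyl group has no neighbouring hydroxyl to cyclise onto, protonation of the vinyl group on C8 would give only a secondary cation, and the chromene is not affected by dilute acid at this temperature.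

## Compound list

1 | 2,4,6-trihydroxyacetophenone | CC(=O)c1c(O)cc(O)cc1O | starting material
2 | prenyl bromide (1-bromo-3-methylbut-2-ene) | CC(C)=CCBr | starting material
3 | 1-[2,6-dihydroxy-4-(3-methylbut-2-enyloxy)phenyl]ethanone | CC(=O)c1c(O)cc(OCC=C(C)C)cc1O | intermediate
4 | 1-[2,4,6-trihydroxy-3-(2-methylbut-3-en-2-yl)phenyl]ethanone | CC(=O)c1c(O)cc(O)c(C(C)(C)C=C)c1O | intermediate
5 | 1-[2-hydroxy-4,6-bis(methoxymethoxy)-3-(2-methylbut-3-en-2-yl)phenyl]ethanone | CC(=O)c1c(OCOC)cc(OCOC)c(C(C)(C)C=C)c1O | intermediate
6 | 2-bromo-4,5-dimethoxybenzaldehyde | COc1cc(Br)c(C=O)cc1OC | starting material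
7 | 2-bromo-4,5-dihydroxybenzaldehyde | O=Cc1cc(O)c(O)cc1Br | intermediate
8 | 2-bromo-4-hydroxy-5-(methoxymethoxy)benzaldehyde | COCOc1cc(C=O)c(Br)cc1O | intermediate
9 | tributyl(3-methylbut-2-enyl)stannane | CCCC[Sn](CCCC)(CCCC)CC=C(C)C | starting material
10 | 4-hydroxy-5-(methoxymethoxy)-2-(3-methylbut-2-enyl)benzaldehyde | COCOc1cc(C=O)c(CC=C(C)C)cc1O | intermediate
11 | 2-methylbut-3-en-2-ol | C=CC(C)(C)O | starting material
12 | tert-butyl 2-methylbut-3-en-2-yl carbonate | C=CC(C)(C)OC(=O)OC(C)(C)C | intermediate
13 | 5-(methoxymethoxy)-4-(2-methylbut-3-en-2-yloxy)-2-(3-methylbut-2-enyl)benzaldehyde | COCOc1cc(C=O)c(CC=C(C)C)cc1OC(C)(C)C=C | intermediate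
14 | (E)-1-[2-hydroxy-4,6-bis(methoxymethoxy)-3-(2-methylbut-3-en-2-yl)phenyl]-3-[5-(methoxymethoxy)-4-(2-methylbut-3-en-2-yloxy)-2-(3-methylbut-2-enyl)phenyl]prop-2-en-1-one | C=CC(C)(C)c1c(O)c(C(=O)/C=C/c2cc(OCOC)c(OC(C)(C)C=C)cc2CC=C(C)C)c(OCOC)cc1OCOC | intermediate
15 | trans-3-hydroxy-5,7-bis(methoxymethoxy)-2-[5-(methoxymethoxy)-4-(2-methylbut-3-en-2-yloxy)-2-(3-methylbut-2-enyl)phenyl]-8-(2-methylbut-3-en-2-yl)chroman-4-one (racemic, one enantiomer drawn) | CC(C)=CCc1cc(OC(C)(C)C=C)c(OCOC)cc1[C@@H]1[C@H](C(=O)c2c(OCOC)cc(OCOC)c(C(C)(C)C=C)c2O1)O | intermediate (not isolated)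
16 | 3-hydroxy-5,7-bis(methoxymethoxy)-2-[5-(methoxymethoxy)-4-(2-methylbut-3-en-2-yloxy)-2-(3-methylbut-2-enyl)phenyl]-8-(2-methylbut-3-en-2-yl)-4H-chromen-4-one | C=CC(C)(C)c1c(OCOC)cc(OCOC)c2c(=O)c(O)c(-c3cc(OCOC)c(OC(C)(C)C=C)cc3CC=C(C)C)oc12 | intermediate
17 | 3,5,7-tris(methoxymethoxy)-2-[5-(methoxymethoxy)-4-(2-methylbut-3-en-2-yloxy)-2-(3-methylbut-2-enyl)phenyl]-8-(2-methylbut-3-en-2-yl)-4H-chromen-4-one | C=CC(C)(C)c1c(OCOC)cc(OCOC)c2c(=O)c(OCOC)c(-c3cc(OCOC)c(OC(C)(C)C=C)cc3CC=C(C)C)oc12 | intermediate
18 | 2-[4-hydroxy-5-(methoxymethoxy)-2,3-bis(3-methylbut-2-enyl)phenyl]-3,5,7-tris(methoxymethoxy)-8-(2-methylbut-3-en-2-yl)-4H-chromen-4-one | C=CC(C)(C)c1c(OCOC)cc(OCOC)c2c(=O)c(OCOC)c(-c3cc(OCOC)c(O)c(CC=C(C)C)c3CC=C(C)C)oc12 | intermediate (precursor of the key step)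
19 | 2-[5-(methoxymethoxy)-3-(3-methylbut-2-enylidene)-2-(3-methylbut-2-enyl)-4-oxocyclohexa-1,5-dien-1-yl]-3,5,7-tris(methoxymethoxy)-8-(2-methylbut-3-en-2-yl)-4H-chromen-4-one (ortho-quinone methide, exocyclic alkene with the dimethylvinyl group on the carbonyl side) | C=CC(C)(C)c1c(OCOC)cc(OCOC)c2c(=O)c(OCOC)c(C3=C(CC=C(C)C)/C(=C/C=C(C)C)C(=O)C(OCOC)=C3)oc12 | intermediate (not isolated)
20 | 3,5,7-tris(methoxymethoxy)-2-[8-(methoxymethoxy)-2,2-dimethyl-5-(3-methylbut-2-enyl)-2H-chromen-6-yl]-8-(2-methylbut-3-en-2-yl)-4H-chromen-4-one | C=CC(C)(C)c1c(OCOC)cc(OCOC)c2c(=O)c(OCOC)c(-c3cc(OCOC)c4c(c3CC=C(C)C)C=CC(C)(C)O4)oc12 | intermediate (product of the key step)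
21 | broussoflavonol D | C=CC(C)(C)c1c(O)cc(O)c2c(=O)c(O)c(-c3cc(O)c4c(c3CC=C(C)C)C=CC(C)(C)O4)oc12 | target

## Step count and least certain steps

Total step count: 14. Longest linear sequence: 10 steps (steps 4, 5, 6, 8, 9, 10, 11, 12, 13, 14, from 6). The ring A branch (steps 1 to 3) and the carbonate (step 7) join it at steps 9 and 8.

Step 13 (key step). The most likely failures are:
- competing hydride abstraction at the 2'-prenyl methylene, which is activated by the para ether oxygen;
- further oxidation of the chromene once it has formed;
- addition of the reduced quinone to 19 before it can cyclise.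

Fallback, from 8, returning at 20: the pyran is built thermally before ring C. Copper-catalysed alkylation of 8 with 3-chloro-3-methylbut-1-yne (CuCl2 cat., DBU, MeCN, 0 °C) would give 2-bromo-5-(methoxymethoxy)-4-(2-methylbut-3-yn-2-yloxy)benzaldehyde F1. Heating in PhNEt2 at 170 °C should convert it by propargyl Claisen rearrangement, hydrogen shift and 6π closure into 5-bromo-8-(methoxymethoxy)-2,2-dimethyl-2H-chromene-6-carbaldehyde F2. Stille coupling of F2 with 9 under the conditions of step 6 would give 8-(methoxymethoxy)-2,2-dimethyl-5-(3-methylbut-2-enyl)-2H-chromene-6-carbaldehyde F3. Condensation of F3 with 5 as in step 9 would give (E)-1-[2-hydroxy-4,6-bis(methoxymethoxy)-3-(2-methylbut-3-en-2-yl)phenyl]-3-[8-(methoxymethoxy)-2,2-dimethyl-5-(3-methylbut-2-enyl)-2H-chromen-6-yl]prop-2-en-1-one F4. Peroxide cyclisation as in step 10 would give 3-hydroxy-5,7-bis(methoxymethoxy)-2-[8-(methoxymethoxy)-2,2-dimethyl-5-(3-methylbut-2-enyl)-2H-chromen-6-yl]-8-(2-methylbut-3-en-2-yl)-4H-chromen-4-one F5, and capping of O3 as in step 11 gives 20.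

Step 10. The phenoxide may attack the α-carbon in a 5-exo mode and lead toward an aurone. The alkoxy group ortho to the carbonyl on ring A and the ortho-prenyl group crowding the β-carbon both push that way. Oxidation may also stall at the stage of 15.

Fallback, from 13 and 5, returning at 16: ring C is built through the diketone and C3 is oxygenated by metalation. Pinnick oxidation of 13 (NaClO2, NaH2PO4, excess 2-methylbut-2-ene, t-BuOH/H2O) would give 5-(methoxymethoxy)-4-(2-methylbut-3-en-2-yloxy)-2-(3-methylbut-2-enyl)benzoic acid F6. 1,1'-Carbonyldiimidazole would turn it into the acyl imidazole 1-[5-(methoxymethoxy)-4-(2-methylbut-3-en-2-yloxy)-2-(3-methylbut-2-enyl)benzoyl]imidazole F7. C-acylation of the dianion of 5 (LiN(SiMe3)2, 3 equiv, THF, −78 °C) with F7 would give the Baker–Venkataraman-type diketone 1-[2-hydroxy-4,6-bis(methoxymethoxy)-3-(2-methylbut-3-en-2-yl)phenyl]-3-[5-(methoxymethoxy)-4-(2-methylbut-3-en-2-yloxy)-2-(3-methylbut-2-enyl)phenyl]propane-1,3-dione F8. Cyclodehydration in buffered acetic acid (NaOAc, AcOH, 50 °C, below the temperature at which the tertiary ether rearranges) would give 5,7-bis(methoxymethoxy)-2-[5-(methoxymethoxy)-4-(2-methylbut-3-en-2-yloxy)-2-(3-methylbut-2-enyl)phenyl]-8-(2-methylbut-3-en-2-yl)-4H-chromen-4-one F9. Lithiation of F9 at C3 (LiN(iPr)2, THF, −78 °C), borylation with B(OMe)3 and oxidation of the borate with H2O2/AcOH leads to 16.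

Step 5. The very reactive chloride may erode the preference of the dianion for the oxygen meta to the formyl group, or alkylate both oxygens.

Fallback, from 7, returning at 8: the more acidic hydroxyl is masked first under weak-base conditions. Alkylation of 7 with allyl bromide (NaHCO3, NaI, DMF, 40 °C) would give 4-(allyloxy)-2-bromo-5-hydroxybenzaldehyde F10. Acetal formation (MOMCl, iPr2NEt, CH2Cl2) would give 4-(allyloxy)-2-bromo-5-(methoxymethoxy)benzaldehyde F11. Palladium-catalysed allyl transfer to methoxide (Pd(PPh3)4 cat., K2CO3, MeOH, rt, at which temperature the aryl bromide should not react) would release 8.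

Step 3. The second acetal may go onto the hydroxyl next to the tert-alkyl group instead of the one next to hydrogen, which would lead in the end to the C6 isomer. The hindered 4-hydroxyl may also be protected incompletely.

Fallback, from 3, returning at 5: the order is changed so that chelation, not steric discrimination, sets the regiochemistry. Mono-protection of 3 (MOMCl, 1.05 equiv, iPr2NEt, CH2Cl2) would give 1-[2-hydroxy-6-(methoxymethoxy)-4-(3-methylbut-2-enyloxy)phenyl]ethanone F12. Its Claisen rearrangement (PhNEt2, 190 °C) is directed by bond fixation of the chelated ortho-hydroxyketone to the carbon between the chelated hydroxyl and the ether oxygen, which would give 1-[2,4-dihydroxy-6-(methoxymethoxy)-3-(2-methylbut-3-en-2-yl)phenyl]ethanone F13. Protection of its only non-chelated hydroxyl gives 5.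

Step 8. Zerovalent palladium may re-ionise the kinetic tertiary ether, whose phenoxide para to the formyl group is a good leaving group, and equilibrate it to the linear prenyl ether. C-allylation ortho to the phenoxide is a second possibility.

Fallback, from 10, returning at 13: the tertiary carbon–oxygen bond is made by copper-catalysed propargylic substitution and the alkene by partial reduction. Alkylation of 10 with 3-chloro-3-methylbut-1-yne (CuCl2 cat., DBU, MeCN, 0 °C) would give 5-(methoxymethoxy)-4-(2-methylbut-3-yn-2-yloxy)-2-(3-methylbut-2-enyl)benzaldehyde F14. Semi-hydrogenation (H2, Pd/CaCO3 poisoned with Pb(OAc)2, quinoline, EtOAc), which leaves the trisubstituted prenyl alkene and the aldehyde alone, gives 13.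

## Further compounds

F1 | step 13 | 2-bromo-5-(methoxymethoxy)-4-(2-methylbut-3-yn-2-yloxy)benzaldehyde | COCOc1cc(C=O)c(Br)cc1OC(C)(C)C#C
F2 | step 13 | 5-bromo-8-(methoxymethoxy)-2,2-dimethyl-2H-chromene-6-carbaldehyde | COCOc1cc(C=O)c(Br)c2C=CC(C)(C)Oc12
F3 | step 13 | 8-(methoxymethoxy)-2,2-dimethyl-5-(3-methylbut-2-enyl)-2H-chromene-6-carbaldehyde | COCOc1cc(C=O)c(CC=C(C)C)c2C=CC(C)(C)Oc12
F4 | step 13 | (E)-1-[2-hydroxy-4,6-bis(methoxymethoxy)-3-(2-methylbut-3-en-2-yl)phenyl]-3-[8-(methoxymethoxy)-2,2-dimethyl-5-(3-methylbut-2-enyl)-2H-chromen-6-yl]prop-2-en-1-one | C=CC(C)(C)c1c(O)c(C(=O)/C=C/c2cc(OCOC)c3OC(C)(C)C=Cc3c2CC=C(C)C)c(OCOC)cc1OCOC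
F5 | step 13 | 3-hydroxy-5,7-bis(methoxymethoxy)-2-[8-(methoxymethoxy)-2,2-dimethyl-5-(3-methylbut-2-enyl)-2H-chromen-6-yl]-8-(2-methylbut-3-en-2-yl)-4H-chromen-4-one | C=CC(C)(C)c1c(OCOC)cc(OCOC)c2c(=O)c(O)c(-c3cc(OCOC)c4OC(C)(C)C=Cc4c3CC=C(C)C)oc12
F6 | step 10 | 5-(methoxymethoxy)-4-(2-methylbut-3-en-2-yloxy)-2-(3-methylbut-2-enyl)benzoic acid | COCOc1cc(C(=O)O)c(CC=C(C)C)cc1OC(C)(C)C=C
F7 | step 10 | 1-[5-(methoxymethoxy)-4-(2-methylbut-3-en-2-yloxy)-2-(3-methylbut-2-enyl)benzoyl]imidazole | COCOc1cc(C(=O)n2ccnc2)c(CC=C(C)C)cc1OC(C)(C)C=C
F8 | step 10 | 1-[2-hydroxy-4,6-bis(methoxymethoxy)-3-(2-methylbut-3-en-2-yl)phenyl]-3-[5-(methoxymethoxy)-4-(2-methylbut-3-en-2-yloxy)-2-(3-methylbut-2-enyl)phenyl]propane-1,3-dione | C=CC(C)(C)c1c(O)c(C(=O)CC(=O)c2cc(OCOC)c(OC(C)(C)C=C)cc2CC=C(C)C)c(OCOC)cc1OCOC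
F9 | step 10 | 5,7-bis(methoxymethoxy)-2-[5-(methoxymethoxy)-4-(2-methylbut-3-en-2-yloxy)-2-(3-methylbut-2-enyl)phenyl]-8-(2-methylbut-3-en-2-yl)-4H-chromen-4-one | C=CC(C)(C)c1c(OCOC)cc(OCOC)c2c(=O)cc(-c3cc(OCOC)c(OC(C)(C)C=C)cc3CC=C(C)C)oc12
F10 | step 5 | 4-(allyloxy)-2-bromo-5-hydroxybenzaldehyde | C=CCOc1cc(Br)c(C=O)cc1O
F11 | step 5 | 4-(allyloxy)-2-bromo-5-(methoxymethoxy)benzaldehyde | C=CCOc1cc(Br)c(C=O)cc1OCOC
F12 | step 3 | 1-[2-hydroxy-6-(methoxymethoxy)-4-(3-methylbut-2-enyloxy)phenyl]ethanone | CC(=O)c1c(O)cc(OCC=C(C)C)cc1OCOC
F13 | step 3 | 1-[2,4-dihydroxy-6-(methoxymethoxy)-3-(2-methylbut-3-en-2-yl)phenyl]ethanone | CC(=O)c1c(OCOC)cc(O)c(C(C)(C)C=C)c1O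
F14 | step 8 | 5-(methoxymethoxy)-4-(2-methylbut-3-yn-2-yloxy)-2-(3-methylbut-2-enyl)benzaldehyde | COCOc1cc(C=O)c(CC=C(C)C)cc1OC(C)(C)C#C
A1 | alternative 1 | 1-[2-hydroxy-6-(methoxymethoxy)-4-(3-methylbut-2-enyloxy)phenyl]-3-[8-(methoxymethoxy)-2,2-dimethyl-5-(3-methylbut-2-enyl)-2H-chromen-6-yl]prop-2-yn-1-one | CC(C)=CCOc1cc(O)c(C(=O)C#Cc2cc(OCOC)c3c(c2CC=C(C)C)C=CC(C)(C)O3)c(OCOC)c1
A2 | alternative 1 | 3-(methoxymethoxy)-5-(3-methylbut-2-enyloxy)benzyne | COCOC1=CC(OCC=C(C)C)=CC#C1
A3 | alternative 1 | 3-[8-(methoxymethoxy)-2,2-dimethyl-5-(3-methylbut-2-enyl)-2H-chromen-6-yl]prop-2-ynoic acid | OC(=O)C#Cc1cc(OCOC)c2c(c1CC=C(C)C)C=CC(C)(C)O2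
A4 | alternative 1 | 5-(methoxymethoxy)-2-[8-(methoxymethoxy)-2,2-dimethyl-5-(3-methylbut-2-enyl)-2H-chromen-6-yl]-7-(3-methylbut-2-enyloxy)-4H-chromen-4-one | CC(C)=CCOc1cc(OCOC)c2c(=O)cc(-c3cc(OCOC)c4c(c3CC=C(C)C)C=CC(C)(C)O4)oc2c1
A5 | alternative 2 | methyl 8-(tert-butyldimethylsilyloxy)-2,2-dimethyl-5-(3-methylbut-2-enyl)-2H-chromene-6-carboxylate | COC(=O)c1cc(O[Si](C)(C)C(C)(C)C)c2c(c1CC=C(C)C)C=CC(C)(C)O2
A6 | alternative 2 | 8-(tert-butyldimethylsilyloxy)-2,2-dimethyl-2H,5H-pyrano[3,2-c]pyran-5-one | O=C1OC=C(O[Si](C)(C)C(C)(C)C)C2=C1C=CC(C)(C)O2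
A7 | alternative 2 | methyl 6-methylhept-5-en-2-ynoate | COC(=O)C#CCC=C(C)C
A8 | alternative 3 | 5,7-bis(methoxymethoxy)-2-[8-(methoxymethoxy)-2,2-dimethyl-5-(3-methylbut-2-enyl)-2H-chromen-6-yl]-8-(2-methylbut-3-en-2-yl)-4H-chromen-4-one | C=CC(C)(C)c1c(OCOC)cc(OCOC)c2c(=O)cc(-c3cc(OCOC)c4c(c3CC=C(C)C)C=CC(C)(C)O4)oc12
A9 | alternative 3 | 3,5-bis(methoxymethoxy)-2-(2-methylbut-3-en-2-yl)-6-[2-(triphenylphosphoranylidene)acetyl]phenyl 8-(methoxymethoxy)-2,2-dimethyl-5-(3-methylbut-2-enyl)-2H-chromene-6-carboxylate | C=CC(C)(C)c1c(OCOC)cc(OCOC)c(C(=O)C=P(c2ccccc2)(c2ccccc2)c2ccccc2)c1OC(=O)c1cc(OCOC)c2c(c1CC=C(C)C)C=CC(C)(C)O2
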